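Everything rests on growing ring B from a ketone side chain on the finished, enantiopure A/C chroman instead of coupling an arene. Ring B bears oxygen on C2' and C4', and ring D is fused through C3', the carbon flanked by both. That is the position (C2) at which a cyclohexane-1,3-dione condenses with an enal, and the key step exploits it. In one operation the ketone's methylene carbon is bonded to methyl acrylate (C1'–C6') and its methyl carbon to the ester carbonyl (C3'–C4'), closing the six-membered carbocycle. The precursor is (S)-1-[7-(methoxymethoxy)-8-prenylchroman-3-yl]propan-2-one. Its only stereocentre, C3, comes from an oxazolidinone-directed benzylation, and its MOM group also steers the C8 prenylation.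

Key step: step 12

Remark: isoflavan numbering is used (O1, C2–C4, C4a–C8a for rings C and A, primed locants for ring B); the target stereocentre is read as (3S), and C3 keeps one spatial arrangement from step 6 onward, its descriptor changing from R to S in step 11 (and formally back in the selenium compounds 27 and 28) only because the CIP ranking of its neighbours changes.

Step 1
Reactants: 1 2,4-dihydroxybenzaldehyde
Product: 2 2-hydroxy-4-(methoxymethoxy)benzaldehyde
Conditions: MOMCl (1.05 equiv), K2CO3, acetone, 0 °C to rt
Reagents that add atoms: chloromethyl methyl ether, COCCl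
Why: Williamson-type O-alkylation should take place only at the 4-OH, because the 2-OH is locked in a hydrogen bond to the formyl oxygen and is much the poorer nucleophile under mild carbonate conditions.

Step 2
Reactants: 2 2-hydroxy-4-(methoxymethoxy)benzaldehyde
Product: 3 2-(allyloxy)-4-(methoxymethoxy)benzaldehyde
Conditions: allyl bromide, K2CO3, DMF, 50 °C
Reagents that add atoms: allyl bromide, C=CCBr
Why: Williamson etherification of the remaining chelated phenol under slightly more forcing conditions should install an allyl ether that survives hydride, bromination and enolate chemistry and can later be removed by zerovalent palladium without touching the MOM group.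

Step 3
Reactants: 3 2-(allyloxy)-4-(methoxymethoxy)benzaldehyde
Product: 4 [2-(allyloxy)-4-(methoxymethoxy)phenyl]methanol
Conditions: NaBH4, MeOH, 0 °C
Reagents that add atoms: none
Why: Borohydride 1,2-reduction of the aryl aldehyde is chemoselective, the acetal, the aryl ethers and the isolated alkene being inert to NaBH4.

Step 4
Reactants: 4 [2-(allyloxy)-4-(methoxymethoxy)phenyl]methanol
Product: 5 2-(allyloxy)-1-(bromomethyl)-4-(methoxymethoxy)benzene
Conditions: CBr4, PPh3, CH2Cl2, 0 °C; short silica pad, used the same day
Reagents that add atoms: carbon tetrabromide, BrC(Br)(Br)Br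
Why: The Appel reaction converts the benzylic alcohol into the bromide by SN2 displacement of an alkoxyphosphonium ion under essentially neutral conditions, which spares the MOM acetal, and the labile electron-rich bromide is used at once for that reason.

Step 5
Reactants: 6 (S)-4-benzyloxazolidin-2-one; 7 pent-4-enoyl chloride
Product: 8 (S)-4-benzyl-3-(pent-4-enoyl)oxazolidin-2-one
Conditions: Et3N, DMAP (10 mol%), CH2Cl2, 0 °C to rt
Reagents that add atoms: none
Why: DMAP-catalysed N-acylation of the oxazolidinone with the acid chloride is a standard entry to the Evans imide and does not touch the auxiliary stereocentre.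

Step 6
Reactants: 8 (S)-4-benzyl-3-(pent-4-enoyl)oxazolidin-2-one; 5 2-(allyloxy)-1-(bromomethyl)-4-(methoxymethoxy)benzene
Product: 10 (S)-4-benzyl-3-{(R)-2-[2-(allyloxy)-4-(methoxymethoxy)benzyl]pent-4-enoyl}oxazolidin-2-one, via sodium Z-enolate 9 (not isolated)
Conditions: NaN(SiMe3)2 (1.1 equiv), THF, −78 °C; then 5, −78 to −30 °C
Reagents that add atoms: none
Why: Evans asymmetric alkylation: deprotonation should give the chelated Z-enolate 9, one face of which is screened by the C4 benzyl group of the (S)-auxiliary, so the reactive benzylic bromide attacks the open face in an SN2 step and sets the future C3 with the (R) descriptor shown.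

Step 7
Reactants: 10 the alkylated imide
Product: 11 (R)-2-[2-(allyloxy)-4-(methoxymethoxy)benzyl]pent-4-en-1-ol
Conditions: LiBH4, THF, 0 °C to rt
Reagents that add atoms: none
Why: Reductive removal of the auxiliary with LiBH4 (hydride attack at the exocyclic imide carbonyl) should give the primary alcohol without enolisation, so the new stereocentre is kept and the auxiliary can be recovered.

Step 8
Reactants: 11 (R)-2-[2-(allyloxy)-4-(methoxymethoxy)benzyl]pent-4-en-1-ol
Product: 12 (R)-2-[2-(hydroxymethyl)pent-4-en-1-yl]-5-(methoxymethoxy)phenol
Conditions: Pd(PPh3)4 (5 mol%), morpholine, THF, rt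
Reagents that add atoms: none
Why: Tsuji–Trost-type deallylation: zerovalent palladium ionises only the allyl aryl ether to a π-allyl complex that morpholine intercepts, while the C-allyl group, the MOM ether and the alcohol offer no leaving group.

Step 9
Reactants: 12 (R)-2-[2-(hydroxymethyl)pent-4-en-1-yl]-5-(methoxymethoxy)phenol
Product: 13 (R)-3-allyl-7-(methoxymethoxy)chroman
Conditions: PPh3, DIAD, THF (0.05 M), 0 °C to rt
Reagents that add atoms: none
Why: Intramolecular Mitsunobu etherification (6-exo-tet SN2 of the phenoxide on the activated primary carbinol) should close ring C at a carbon that is not stereogenic, so C3 is untouched.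

Step 10
Reactants: 13 (R)-3-allyl-7-(methoxymethoxy)chroman; 14 prenyl bromide (1-bromo-3-methylbut-2-ene)
Product: 16 (R)-3-allyl-7-(methoxymethoxy)-8-(3-methylbut-2-en-1-yl)chroman, via 8-lithiochroman 15 (not isolated)
Conditions: n-BuLi (1.2 equiv), THF, 0 °C; CuBr·SMe2 (20 mol%), 14, −78 °C to rt
Reagents that add atoms: none
Why: Directed ortho-metalation: the MOM ether and the ring oxygen O1 jointly coordinate the base and acidify the C8–H that lies between them, and copper-assisted SN2 coupling of aryllithium 15 with prenyl bromide should deliver the linear prenyl group.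

Step 11
Reactants: 16 (R)-3-allyl-7-(methoxymethoxy)-8-(3-methylbut-2-en-1-yl)chroman
Product: 17 (S)-1-[7-(methoxymethoxy)-8-(3-methylbut-2-en-1-yl)chroman-3-yl]propan-2-one
Conditions: PdCl2 (10 mol%), CuCl (1 equiv), O2 (1 atm), DMF/H2O 7:1, rt
Reagents that add atoms: water, O
Why: Tsuji–Wacker oxidation: divalent palladium binds the monosubstituted alkene far better than the trisubstituted prenyl alkene, and Markovnikov hydroxypalladation followed by β-hydride elimination should give the methyl ketone with C3 unchanged in space.

Step 12
Reactants: 17 (S)-1-[7-(methoxymethoxy)-8-(3-methylbut-2-en-1-yl)chroman-3-yl]propan-2-one; 18 methyl acrylate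
Product: 22 4-[(S)-7-(methoxymethoxy)-8-prenylchroman-3-yl]cyclohexane-1,3-dione (both epimers at C1'), via internal potassium enolate 19 (not isolated), via keto ester 20 (not isolated), via potassium dionate 21 (not isolated)
Conditions: KOtBu (2.2 equiv), THF, −10 °C; 18 (1.05 equiv) added over 1 h; to rt; AcOH quench
Reagents that add atoms: none
Why: KOtBu equilibrates the enolates of 17, the more substituted one 19 (at the CH2 attached to C3) adds to methyl acrylate in a Michael reaction (C1'–C6') to give keto ester 20, and after proton transfer the methyl-side enolate attacks the ester carbonyl and expels methoxide (C3'–C4'), the acidic dione being held at once as its potassium enolate 21, which makes the sequence irreversible until the acetic acid quench. The closest known reaction type is the consecutive Michael–Claisen synthesis of 4-alkylcyclohexane-1,3-diones from alkyl methyl ketones and acrylates under tert-butoxide. The carbocycle closes in the favoured 6-(enolendo)-exo-trig mode, an intramolecular Claisen (Dieckmann-like) acylation. The only new stereocentre, C1', forms without control and stays enolisable, which is harmless because it becomes sp2 in step 14, whereas C3 is β to the carbonyl, carries no acidic hydrogen and no leaving group, so its configuration should survive. The step needs C-alkylation at the methylene and acylation from the methyl group: the thermodynamic preference for the internal enolate secures the first, and an adduct formed at the methyl carbon could cyclise only through the carbon that bears the bulky chromanyl group, whereas 20 closes through an unhindered CH3-derived enolate. Slow addition of one equivalent of acrylate at low temperature to excess base should hold back a second Michael addition and acrylate polymerisation, and the MOM ether, the aryl ethers and the prenyl alkene are inert to KOtBu in THF at or below room temperature.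

Step 13
Reactants: 22 4-[(S)-7-(methoxymethoxy)-8-prenylchroman-3-yl]cyclohexane-1,3-dione; 23 3-methylbut-2-enal
Product: 25 6-[(S)-7-(methoxymethoxy)-8-prenylchroman-3-yl]-2,2-dimethyl-7,8-dihydro-2H-chromen-5(6H)-one (both epimers at C1'), via 1-oxatriene 24 (not isolated)
Conditions: 23 (1.3 equiv), ethylenediammonium diacetate (20 mol%), toluene, rt, then 90 °C
Reagents that add atoms: none
Why: Knoevenagel condensation at C3', the only carbon flanked by both carbonyl groups, should give 1-oxatriene 24, and because its oxa-6π electrocyclisation is reversible on heating the ring D oxygen should settle on C4', remote from the bulky chromanyl group, in line with the known preference of 4-substituted cyclohexane-1,3-diones to form enol ethers at the unhindered carbonyl.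

Step 14
Reactants: 25 the pyran-fused cyclohexenone
Product: 30 6-[(S)-7-(methoxymethoxy)-8-prenylchroman-3-yl]-2,2-dimethyl-2H-chromen-5-ol, via lithium enolate 26 (not isolated), via C1' selenide 27 (not isolated), via selenoxide 28 (not isolated), via cross-conjugated dienone 29 (not isolated)
Conditions: LiN(iPr)2 (LDA, 1.2 equiv), THF, −78 °C; PhSeCl (1.1 equiv), −78 °C; crude, 30% H2O2, pyridine, CH2Cl2, 0 °C to rt
Reagents that add atoms: none
Why: α-Selenenylation and selenoxide syn-elimination: kinetic deprotonation of the vinylogous ester at C1' gives enolate 26, selenide 27 is oxidised at selenium faster than any alkene reacts, selenoxide 28 eliminates toward the ring C6'–H (a CH2, favoured over the hindered exocyclic C3–H methine), and dienone 29 tautomerises to the phenol, all without the hydride-abstracting quinones that would endanger the C4 and C8 benzylic positions of ring A.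

Step 15
Reactants: 30 the 7-O-MOM ether of the target
Product: 31 6-[(3S)-7-hydroxy-8-(3-methylbut-2-en-1-yl)chroman-3-yl]-2,2-dimethyl-2H-chromen-5-ol (CNP0263294.1)
Conditions: p-TsOH·H2O (10 mol%), MeOH, 40 °C, stopped at full conversion
Reagents that add atoms: none
Why: Acid-catalysed transacetalisation: the MOM acetal ionises through an oxocarbenium ion much faster than the prenyl or chromene double bonds are protonated, so brief exposure to catalytic acid in methanol should free the 7-OH without cyclising the ortho-prenylphenol.

Compound list
1 | 2,4-dihydroxybenzaldehyde | O=Cc1ccc(O)cc1O | starting material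
2 | 2-hydroxy-4-(methoxymethoxy)benzaldehyde | O=Cc1ccc(OCOC)cc1O | intermediate
3 | 2-(allyloxy)-4-(methoxymethoxy)benzaldehyde | O=Cc1ccc(OCOC)cc1OCC=C | intermediate
4 | [2-(allyloxy)-4-(methoxymethoxy)phenyl]methanol | OCc1ccc(OCOC)cc1OCC=C | intermediate
5 | 2-(allyloxy)-1-(bromomethyl)-4-(methoxymethoxy)benzene | BrCc1ccc(OCOC)cc1OCC=C | intermediate
6 | (S)-4-benzyloxazolidin-2-one | O=C1N[C@@H](Cc2ccccc2)CO1 | starting material
7 | pent-4-enoyl chloride | C=CCCC(=O)Cl | starting material
8 | (S)-4-benzyl-3-(pent-4-enoyl)oxazolidin-2-one | C=CCCC(=O)N1C(=O)OC[C@@H]1Cc1ccccc1 | intermediate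
9 | sodium Z-enolate of 8 | [Na+].C=CC/C=C(\[O-])N1C(=O)OC[C@@H]1Cc1ccccc1 | intermediate
10 | (S)-4-benzyl-3-{(R)-2-[2-(allyloxy)-4-(methoxymethoxy)benzyl]pent-4-enoyl}oxazolidin-2-one | C=CC[C@H](Cc1ccc(OCOC)cc1OCC=C)C(=O)N1C(=O)OC[C@@H]1Cc1ccccc1 | intermediate
11 | (R)-2-[2-(allyloxy)-4-(methoxymethoxy)benzyl]pent-4-en-1-ol | C=CC[C@@H](CO)Cc1ccc(OCOC)cc1OCC=C | intermediate
12 | (R)-2-[2-(hydroxymethyl)pent-4-en-1-yl]-5-(methoxymethoxy)phenol | C=CC[C@@H](CO)Cc1ccc(OCOC)cc1O | intermediate
13 | (R)-3-allyl-7-(methoxymethoxy)chroman | COCOc1ccc2c(c1)OC[C@H](CC=C)C2 | intermediate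
14 | prenyl bromide (1-bromo-3-methylbut-2-ene) | CC(C)=CCBr | starting material
15 | 8-lithio derivative of 13 | [Li]c1c(OCOC)ccc2c1OC[C@H](CC=C)C2 | intermediate
16 | (R)-3-allyl-7-(methoxymethoxy)-8-(3-methylbut-2-en-1-yl)chroman | CC(C)=CCc1c(OCOC)ccc2c1OC[C@H](CC=C)C2 | intermediate
17 | (S)-1-[7-(methoxymethoxy)-8-(3-methylbut-2-en-1-yl)chroman-3-yl]propan-2-one | CC(C)=CCc1c(OCOC)ccc2c1OC[C@H](CC(C)=O)C2 | intermediate
18 | methyl acrylate | C=CC(=O)OC | starting material
19 | internal (C1'=C2') potassium enolate of 17 | [K+].CC(C)=CCc1c(OCOC)ccc2c1OC[C@H](C=C(C)[O-])C2 | intermediate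
20 | methyl 4-[(S)-7-(methoxymethoxy)-8-prenylchroman-3-yl]-5-oxohexanoate (both epimers at C1') | CC(C)=CCc1c(OCOC)ccc2c1OC[C@H](C(CCC(=O)OC)C(C)=O)C2 | intermediate
21 | potassium enolate of dione 22 | [K+].CC(C)=CCc1c(OCOC)ccc2c1OC[C@H](C1CCC(=O)C=C1[O-])C2 | intermediate
22 | 4-[(S)-7-(methoxymethoxy)-8-prenylchroman-3-yl]cyclohexane-1,3-dione (both epimers at C1') | CC(C)=CCc1c(OCOC)ccc2c1OC[C@H](C1CCC(=O)CC1=O)C2 | intermediate
23 | 3-methylbut-2-enal | CC(C)=CC=O | starting material
24 | 2-(3-methylbut-2-en-1-ylidene) derivative of 22 (1-oxatriene) | CC(C)=CCc1c(OCOC)ccc2c1OC[C@H](C1CCC(=O)C(=CC=C(C)C)C1=O)C2 | intermediate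
25 | 6-[(S)-7-(methoxymethoxy)-8-prenylchroman-3-yl]-2,2-dimethyl-7,8-dihydro-2H-chromen-5(6H)-one (both epimers at C1') | CC(C)=CCc1c(OCOC)ccc2c1OC[C@H](C1CCC3=C(C=CC(C)(C)O3)C1=O)C2 | intermediate
26 | lithium C1'=C2' enolate of 25 | [Li+].CC(C)=CCc1c(OCOC)ccc2c1OC[C@H](C1=C([O-])C3=C(CC1)OC(C)(C)C=C3)C2 | intermediate
27 | C1'-(phenylselanyl) derivative of 25 (C3 in space as in 25) | CC(C)=CCc1c(OCOC)ccc2c1OC[C@H](C1([Se]c3ccccc3)CCC3=C(C=CC(C)(C)O3)C1=O)C2 | intermediate
28 | selenoxide of 27 (C3 in space as in 25) | CC(C)=CCc1c(OCOC)ccc2c1OC[C@H](C1([Se](=O)c3ccccc3)CCC3=C(C=CC(C)(C)O3)C1=O)C2 | intermediate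
29 | 6-[(S)-7-(methoxymethoxy)-8-prenylchroman-3-yl]-2,2-dimethyl-2H-chromen-5(8H)-one (C1'=C6' dienone) | CC(C)=CCc1c(OCOC)ccc2c1OC[C@H](C1=CCC3=C(C=CC(C)(C)O3)C1=O)C2 | intermediate
30 | 6-[(S)-7-(methoxymethoxy)-8-prenylchroman-3-yl]-2,2-dimethyl-2H-chromen-5-ol | CC(C)=CCc1c(OCOC)ccc2c1OC[C@H](c1ccc3c(c1O)C=CC(C)(C)O3)C2 | intermediate
31 | 6-[(3S)-7-hydroxy-8-(3-methylbut-2-en-1-yl)chroman-3-yl]-2,2-dimethyl-2H-chromen-5-ol | CC(C)=CCc1c(O)ccc2c1OC[C@H](c1ccc3c(c1O)C=CC(C)(C)O3)C2 | target

Total step count: 15. Longest linear sequence: 14 (steps 1–4 and 6–15).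

Steps most likely to fail

Step 12. Regiocontrol in the Michael step may be lost, because the methyl-side enolate competes kinetically with the β-branched methylene. A second conjugate addition before ring closure, or anionic polymerisation of the acrylate, is also possible. The fallback sets out from 17 and fixes the enolate position before any C–C bond is made.
- Equilibrating silylation (Me3SiCl, Et3N, DMF, 80 °C) should favour the internal (Z)-trimethylsilyl enol ether F1, which is freed from its terminal isomer on triethylamine-deactivated silica.
- MeLi (THF, 0 °C) then releases the regiodefined lithium enolate F2, which is cooled to −78 °C and treated with methyl acrylate 18 under non-equilibrating conditions.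
- Keto ester 20 is now isolated and purified, and a separate treatment with KOtBu in THF closes the ring, so the fallback rejoins the route at 22.

Step 13. The oxatriene may close onto the carbonyl oxygen next to the chromanyl group, the two closure modes may not equilibrate fully, or a second dione molecule may intercept the alkylidene intermediate. The fallback replaces selectivity in the flask by separation and recycling.
- Setting out from 22, the condensation is run at room temperature with the dione added slowly to excess 23, and the two pyranones are separated by chromatography.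
- The regioisomeric pyranone F3 (ring D oxygen on C2') is heated on its own in toluene at 110–130 °C in a sealed tube.
- Retro-oxa-6π opening returns it to the shared oxatriene 24, which recloses, and repeated separate-and-heat cycles should drain the material into 25, where the route is rejoined.

Step 14. Three processes are of concern:
- enolisation and C–Se bond formation at the hindered, fully substituted C1' may be sluggish;
- the selenium electrophile or the peroxide may attack the prenyl and pyran alkenes;
- syn-elimination may run toward the exocyclic C3–H, which would erase the stereocentre.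

The fallback sets out from 25 and moves the handle from C1' to C5' by a different mechanism.
- Soft enolisation (Me3SiOTf, 1.1 equiv, Et3N, CH2Cl2, −78 to 0 °C) lets the amine remove the more accessible C5'–H and should give the linear silyl dienol ether F4.
- In a Saegusa–Ito oxidation (Pd(OAc)2, 1 equiv, MeCN, rt) divalent palladium attaches at C5', where β-hydride elimination can only take a C6'–H, so C3–H is out of reach and no peroxide is present.
- The resulting 2,4-dienone F5 tautomerises by loss of C1'–H, and the route is rejoined at 30.

Further compounds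
F1 | step 12 | (Z)-trimethylsilyl enol ether of 17 (C1'=C2') | CC(C)=CCc1c(OCOC)ccc2c1OC[C@H](/C=C(/C)O[Si](C)(C)C)C2
F2 | step 12 | lithium (Z)-enolate of 17 (C1'=C2') | [Li+].CC(C)=CCc1c(OCOC)ccc2c1OC[C@H](/C=C(/C)[O-])C2
F3 | step 13 | 8-[(S)-7-(methoxymethoxy)-8-prenylchroman-3-yl]-2,2-dimethyl-7,8-dihydro-2H-chromen-5(6H)-one (ring D oxygen on C2') | CC(C)=CCc1c(OCOC)ccc2c1OC[C@H](C1CCC(=O)C3=C1OC(C)(C)C=C3)C2
F4 | step 14 | linear trimethylsilyl dienol ether of 25 (C2'=C3' and C4'=C5') | CC(C)=CCc1c(OCOC)ccc2c1OC[C@H](C1CC=C3OC(C)(C)C=CC3=C1O[Si](C)(C)C)C2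
F5 | step 14 | 6-[(S)-7-(methoxymethoxy)-8-prenylchroman-3-yl]-2,2-dimethyl-2H-chromen-5(6H)-one (C5'=C6' dienone) | CC(C)=CCc1c(OCOC)ccc2c1OC[C@H](C1C=CC3=C(C=CC(C)(C)O3)C1=O)C2
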